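**Retrosynthetic overview**

1. Target ⇐ diacetylation ⇐ zerovalent-palladium-catalysed 1,4-addition of methacrylic acid to a vinyl epoxide (makes the C14–O ester and the C5=C10 alkene, keeps C6–O) ⇐ bicyclic dienyl α-methylene lactone ⇐ bicyclic enone lactone.
2. Key disconnection, a [3+3] annulation: the cyclohexenone is cut at C8–C9 and at C5=C6. This gives a C3 ketone unit (C9–C10–C5 with the (S) side chain, from (S)-citronellal) and a 4-vinyl-5-menthyloxy-γ-butyrolactone (C6–C7–C8 with C11 and C12).
3. Ring order: the γ-lactone is present from the start (chiral 5-alkoxyfuranone); the six-membered carbocycle is closed second, in the key step.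
4. Enabling feature: C-8 carries the lactone ring oxygen, so it can be an O,O-acetal carbon that ionises to a cyclic acyloxocarbenium ion. The only ring alkene of the target sits on C-5, so the C5–C6 bond can first be made as a C=C by metathesis and the unsaturation moved to C5=C10 later.
5. Stereocontrol: C-4 from citronellal; C-7 by anti conjugate addition to the menthyl acetal; C-8 by anti attack on the oxocarbenium ion; C-6 by catalyst-controlled epoxidation.

Key step: step 7

Remarks on the chemistry:
- Numbering used in the text only: C-1 (CH2OAc) to C-4 (side-chain CH, methyl C-15); ring C-5 (sp2, bears the side chain), C-6 (CHOAc), C-7, C-8 (CH–O), C-9 (CH2), C-10 (sp2, bears C-14H2O); lactone C-11 (=C-13H2), C-12 (C=O).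
- Assumption: (5S)-5-(d-menthyloxy)furan-2(5H)-one (8) is taken as a purchasable compound; it is otherwise available in one step from 5-hydroxyfuran-2(5H)-one and (+)-menthol.

**Route**

Step 1
Reactants: 1 (S)-citronellal
Product: 2 (3S)-3,7-dimethyl-2-methylideneoct-6-enal
Conditions: aq. HCHO (37%), pyrrolidine (10 mol%), EtCO2H (10 mol%), iPrOH, 45 °C
Reagents that add atoms: formaldehyde, C=O
Why: amine-catalysed Mannich-type α-methylenation of an α-unbranched aldehyde (enamine addition to the formaldehyde-derived iminium ion, then elimination); the C-4 stereocentre is β to the carbonyl and is not enolised.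

Step 2
Reactants: 2 (3S)-3,7-dimethyl-2-methylideneoct-6-enal
Product: 3 (4S)-4,8-dimethyl-3-methylidenenon-7-en-2-ol (both C-2 epimers)
Conditions: MeMgBr, THF, −78 °C; aq. NH4Cl
Reagents that add atoms: methylmagnesium bromide, C[Mg]Br
Why: Grignard 1,2-addition to the α-substituted enal; the new carbinol centre is formed without control, which does not matter because it is oxidised in the next step.

Step 3
Reactants: 3 (4S)-4,8-dimethyl-3-methylidenenon-7-en-2-ol
Product: 4 (4S)-4,8-dimethyl-3-methylidenenon-7-en-2-one
Conditions: Dess–Martin periodinane, NaHCO3, CH2Cl2, 0 °C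
Reagents that add atoms: none
Why: Dess–Martin oxidation of the secondary allylic alcohol under buffered conditions should give the α-methylene ketone without isomerising it; the C-4 centre is not enolisable.

Step 4
Reactants: 4 (4S)-4,8-dimethyl-3-methylidenenon-7-en-2-one
Product: 6 (4S)-7-hydroxy-4-methyl-3-methylideneheptan-2-one, via keto aldehyde 5 (not isolated)
Conditions: O3 (1 equiv, Sudan red end point), pyridine, CH2Cl2, −78 °C; PPh3; then NaBH(OAc)3, AcOH, rt
Reagents that add atoms: ozone, O=[O+][O-]
Why: chemoselective ozonolysis, since ozone reacts far faster with the electron-rich trisubstituted alkene than with the electron-poor enone alkene, followed by NaBH(OAc)3 reduction of the aldehyde only.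

Step 5
Reactants: 6 (4S)-7-hydroxy-4-methyl-3-methylideneheptan-2-one
Product: 7 trimethyl{[(4S)-4-methyl-3-methylidene-7-(trimethylsilyloxy)hept-1-en-2-yl]oxy}silane
Conditions: TMSOTf (2.2 equiv), Et3N, CH2Cl2, 0 °C
Reagents that add atoms: trimethylsilyl trifluoromethanesulfonate, C[Si](C)(C)OS(=O)(=O)C(F)(F)F
Why: soft enolisation with a silyl triflate and amine should give a single 2-silyloxy-1,3-diene because only the methyl group of the ketone carries α-hydrogens, and the primary alcohol is silylated in the same operation.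

Step 6
Reactants: 8 (5S)-5-{[(1S,2R,5S)-5-methyl-2-(propan-2-yl)cyclohexyl]oxy}furan-2(5H)-one
Product: 9 (4R,5S)-4-ethenyl-5-{[(1S,2R,5S)-5-methyl-2-(propan-2-yl)cyclohexyl]oxy}oxolan-2-one
Conditions: CH2=CHMgBr, CuBr·SMe2 (10 mol%), THF, −78 → −40 °C; aq. NH4Cl
Reagents that add atoms: vinylmagnesium bromide, C=C[Mg]Br
Why: copper-catalysed conjugate addition of the vinyl Grignard reagent to the γ-alkoxybutenolide should take place anti to the menthyloxy group on the adjacent acetal carbon, which sets C-7 as the 4,5-trans lactone.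

Step 7
Reactants: 9 (4R,5S)-4-ethenyl-5-(menthyloxy)oxolan-2-one; 7 the silyl dienol ether
Product: 11 (3aR,7aR)-5-[(2S)-5-hydroxypentan-2-yl]-3a,7a-dihydro-1-benzofuran-2,6(3H,7H)-dione, via dienone 10 (not isolated)
Conditions: TMSOTf (0.5 equiv), CH2Cl2, −78 → −20 °C; then 2,6-di-tert-butylpyridine, second-generation Hoveyda–Grubbs catalyst (7 mol%), toluene, 70 °C, same flask; 0.1 M HCl, MeOH work-up
Reagents that add atoms: none
Why: TMSOTf silylates the exocyclic menthyloxy oxygen of the lactone acetal and ionises it to the five-membered cyclic acyloxocarbenium ion, which is captured at C-8 by the unsubstituted enol terminus of 7 to give dienone 10 and regenerate TMSOTf (Mukaiyama-type addition; the closest known reactions are Lewis acid substitutions of 5-alkoxy-γ-butyrolactones and anomeric C-glycosylations with silyl enol ethers). The ruthenium alkylidene then loads on the monosubstituted vinyl group at C-7 and closes the cyclohexenone onto the enone methylene with loss of ethylene; this is a six-membered ring-closing olefin metathesis and gives the trans-fused bicycle. C-8 is set in the first stage by attack anti to the neighbouring vinyl group on the nearly planar oxocarbenium ring (1,2-induction from C-7, whose configuration comes from 9); the metathesis creates no stereocentre. The step needs loss of the exocyclic alkoxide rather than the ring carboxylate so that the lactone survives, and reaction of 7 with the oxocarbenium ion rather than with the enone being formed, which low temperature and about one equivalent of 7 should secure. It also needs a single ring size in the metathesis, which is secured because 10 has only two terminal alkenes; this is why C-10 is carried as a ketone and not yet as a methylene.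

Step 8
Reactants: 11 the bicyclic enone lactone
Product: 12 (3aR,7aR)-5-[(2S)-5-hydroxypentan-2-yl]-6-methylidene-3a,6,7,7a-tetrahydro-1-benzofuran-2(3H)-one
Conditions: Zn, CH2Br2, TiCl4, THF–CH2Cl2, 0 °C → rt
Reagents that add atoms: dibromomethane, BrCBr
Why: Takai–Lombardo methylenation converts the ketone into the exocyclic methylene under non-basic conditions, which matters because base would eliminate the lactone oxygen β to the ketone and aromatise the ring; the lactone carbonyl is not attacked.

Step 9
Reactants: 12 the dienyl lactone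
Product: 15 (3aS,7aR)-5-[(2S)-5-hydroxypentan-2-yl]-3,6-dimethylidene-3a,6,7,7a-tetrahydro-1-benzofuran-2(3H)-one, via Mannich base 13 (not isolated), via methiodide 14 (not isolated)
Conditions: LiN(iPr)2 (2.3 equiv), THF, −78 °C; CH2=NMe2+ I−, −78 → 0 °C; then MeI, MeOH, rt; then NaHCO3, CH2Cl2–H2O
Reagents that add atoms: N,N-dimethylmethyleneiminium iodide, C=[N+](C)C.[I-]
Why: α-methylenation of the lactone through its lithium enolate (Mannich reaction, N-methylation, β-elimination) is the standard entry to α-methylene-γ-butyrolactones; the extra base covers the free hydroxyl and no other acidic C–H competes.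

Step 10
Reactants: 15 the α-methylene dienyl lactone
Product: 16 the 5,6-epoxide of 15 (vinyl oxirane; oxirane oxygen on the face opposite H-7; 5R,6S)
Conditions: ent-Shi ketone (L-fructose-derived, 0.3 equiv), KHSO5 (as 2KHSO5·KHSO4·K2SO4), K2CO3, Bu4NHSO4, MeCN–CH2(OMe)2–aq. Na2B4O7 buffer, 0 °C
Reagents that add atoms: potassium peroxymonosulfate, [K+].OOS(=O)(=O)[O-]
Why: in this Shi asymmetric epoxidation the electrophilic dioxirane should attack only the electron-rich trisubstituted ring alkene of the diene, and the ketone enantiomer is chosen, by analogy with 1-substituted cyclohexenes, to deliver oxygen to the face opposite H-7, which fixes C-6.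

Step 11
Reactants: 16 the vinyl oxirane
Product: 17 [(3aR,4S,7aR)-4-hydroxy-5-[(2S)-5-hydroxypentan-2-yl]-3-methylidene-2-oxo-2,3,3a,4,7,7a-hexahydro-1-benzofuran-6-yl]methyl 2-methylprop-2-enoate
Conditions: Pd(PPh3)4 (5 mol%), methacrylic acid (2 equiv), THF, 0 °C → rt
Reagents that add atoms: methacrylic acid, C=C(C)C(=O)O
Why: zerovalent-palladium-catalysed 1,4-addition of a carboxylic acid to a vinyl epoxide (Tsuji–Trost type): ionisation of the tertiary allylic C5–O bond gives a π-allyl complex that the methacrylate should attack at the unhindered CH2 terminus, creating the tetrasubstituted C5=C10 alkene and the C-14 ester while the C6–O bond, and so the C-6 configuration, is untouched.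

Step 12
Reactants: 17 the diol methacrylate
Product: 18 [(3aS,4S,7aR)-4-acetoxy-5-[(2S)-5-acetoxypentan-2-yl]-3-methylidene-2-oxo-2,3,3a,4,7,7a-hexahydro-1-benzofuran-6-yl]methyl 2-methylprop-2-enoate (target)
Conditions: Ac2O, pyridine, DMAP (cat.), CH2Cl2, 0 °C → rt
Reagents that add atoms: acetic anhydride, CC(=O)OC(C)=O
Why: DMAP-catalysed acetylation should esterify the primary and the hindered allylic secondary hydroxyl faster than the lactone can migrate to the C-6 oxygen.

**Compound list**

1 | (S)-citronellal, (3S)-3,7-dimethyloct-6-enal | O=CC[C@@H](C)CCC=C(C)C | starting material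
2 | (3S)-3,7-dimethyl-2-methylideneoct-6-enal | O=CC(=C)[C@@H](C)CCC=C(C)C | intermediate
3 | (4S)-4,8-dimethyl-3-methylidenenon-7-en-2-ol (C-2 epimers) | CC(O)C(=C)[C@@H](C)CCC=C(C)C | intermediate
4 | (4S)-4,8-dimethyl-3-methylidenenon-7-en-2-one | CC(=O)C(=C)[C@@H](C)CCC=C(C)C | intermediate
5 | (4S)-4-methyl-5-methylidene-6-oxoheptanal | CC(=O)C(=C)[C@@H](C)CCC=O | intermediate
6 | (4S)-7-hydroxy-4-methyl-3-methylideneheptan-2-one | CC(=O)C(=C)[C@@H](C)CCCO | intermediate
7 | trimethyl{[(4S)-4-methyl-3-methylidene-7-(trimethylsilyloxy)hept-1-en-2-yl]oxy}silane | C=C(O[Si](C)(C)C)C(=C)[C@@H](C)CCCO[Si](C)(C)C | intermediate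
8 | (5S)-5-{[(1S,2R,5S)-5-methyl-2-(propan-2-yl)cyclohexyl]oxy}furan-2(5H)-one | O=C1C=C[C@@H](O[C@H]2C[C@@H](C)CC[C@@H]2C(C)C)O1 | starting material
9 | (4R,5S)-4-ethenyl-5-{[(1S,2R,5S)-5-methyl-2-(propan-2-yl)cyclohexyl]oxy}oxolan-2-one | O=C1C[C@H](C=C)[C@@H](O[C@H]2C[C@@H](C)CC[C@@H]2C(C)C)O1 | intermediate
10 | (4R,5R)-4-ethenyl-5-[(4S)-4-methyl-3-methylidene-2-oxo-7-(trimethylsilyloxy)heptyl]oxolan-2-one | O=C1C[C@H](C=C)[C@@H](CC(=O)C(=C)[C@@H](C)CCCO[Si](C)(C)C)O1 | intermediate
11 | (3aR,7aR)-5-[(2S)-5-hydroxypentan-2-yl]-3a,7a-dihydro-1-benzofuran-2,6(3H,7H)-dione | O=C1C([C@@H](C)CCCO)=C[C@H]2CC(=O)O[C@@H]2C1 | intermediate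
12 | (3aR,7aR)-5-[(2S)-5-hydroxypentan-2-yl]-6-methylidene-3a,6,7,7a-tetrahydro-1-benzofuran-2(3H)-one | C=C1C([C@@H](C)CCCO)=C[C@H]2CC(=O)O[C@@H]2C1 | intermediate
13 | 3-[(dimethylamino)methyl] derivative of 12 (Mannich base, C-11 epimers) | C=C1C([C@@H](C)CCCO)=C[C@H]2C(CN(C)C)C(=O)O[C@@H]2C1 | intermediate
14 | trimethylammonium iodide of 13 | C=C1C([C@@H](C)CCCO)=C[C@H]2C(C[N+](C)(C)C)C(=O)O[C@@H]2C1.[I-] | intermediate
15 | (3aS,7aR)-5-[(2S)-5-hydroxypentan-2-yl]-3,6-dimethylidene-3a,6,7,7a-tetrahydro-1-benzofuran-2(3H)-one | C=C1C([C@@H](C)CCCO)=C[C@H]2C(=C)C(=O)O[C@@H]2C1 | intermediate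
16 | 5,6-epoxide of 15 (5R,6S; oxirane oxygen opposite H-7; vinyl oxirane) | C=C1C[C@H]2OC(=O)C(=C)[C@@H]2[C@@H]3O[C@]13[C@@H](C)CCCO | intermediate
17 | [(3aR,4S,7aR)-4-hydroxy-5-[(2S)-5-hydroxypentan-2-yl]-3-methylidene-2-oxo-2,3,3a,4,7,7a-hexahydro-1-benzofuran-6-yl]methyl 2-methylprop-2-enoate | C=C(C)C(=O)OCC1=C([C@@H](C)CCCO)[C@@H](O)[C@H]2C(=C)C(=O)O[C@@H]2C1 | intermediate
18 | [(3aS,4S,7aR)-4-acetoxy-5-[(2S)-5-acetoxypentan-2-yl]-3-methylidene-2-oxo-2,3,3a,4,7,7a-hexahydro-1-benzofuran-6-yl]methyl 2-methylprop-2-enoate | C=C(C)C(=O)OCC1=C([C@@H](C)CCCOC(C)=O)[C@@H](OC(C)=O)[C@H]2C(=C)C(=O)O[C@@H]2C1 | target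

**Step count and risks**

Total step count: 12. Longest linear sequence: 11 (steps 1–5, then 7–12).

Steps most likely to fail:

Step 7. The ring closure may stall, because the enone alkene is 1,1-disubstituted, electron-poor and next to a branched carbon. The Lewis-acid- and polymerisation-sensitive α-methylene ketone may also be lost before it cyclises. The fallback sets out from 9 (with 1 as the source of the other half) and comes back at 11; it closes the ring by aldol condensation instead of metathesis and needs no α-methylene ketone. Compound 1 is treated with MeMgBr to give (4S)-4,8-dimethylnon-7-en-2-ol F1, which is oxidised with Dess–Martin periodinane to (4S)-4,8-dimethylnon-7-en-2-one F2. Ozonolysis and NaBH(OAc)3 reduction give (4S)-7-hydroxy-4-methylheptan-2-one F3, and kinetic silylation (LiN(iPr)2, TMSCl, −78 °C) gives the terminal bis-silyl enol ether F4. TMSOTf-mediated coupling of F4 with 9 and mild acid work-up should give the trans keto lactone F5. Ozonolysis of its only alkene gives the keto aldehyde F6, which is closed to 11 by acid-mediated intramolecular aldol condensation (TsOH, benzene, 40 °C).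

Step 10. Facial selectivity may be poor if the catalyst works against the intrinsic bias of the bicyclic diene, and the lactone may suffer in the basic medium. The fallback sets out from 15 and comes back at 18; it accepts the other face and corrects C-6 by inversion. Epoxidation of 15 with the D-fructose-derived Shi ketone should give the diastereomeric vinyl oxirane F7. Opening with Pd(PPh3)4 and methacrylic acid as in step 11 gives the C-6 epimeric diol methacrylate F8. A Mitsunobu reaction with acetic acid (PPh3, diisopropyl azodicarboxylate, THF) then esterifies the primary alcohol and inverts C-6 to give 18 directly.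

Step 11. The carboxylate may attack the tertiary terminus, the C-6 alkoxide may attack the lactone carbonyl, or the vinyl oxirane may isomerise to a carbonyl compound. The fallback sets out from 16 and comes back at 17; it replaces the π-allyl chemistry by halide opening and substitution. MgBr2·OEt2 (Et2O–THF, −20 °C) opens the vinyl oxirane to the primary allylic bromide F9, leaving the C-6 oxygen untouched. SN2 displacement with CsO2CC(CH3)=CH2 in DMF at 0 °C gives 17.

Further compounds
F1 | step 7 | (4S)-4,8-dimethylnon-7-en-2-ol (C-2 epimers) | CC(O)C[C@@H](C)CCC=C(C)C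
F2 | step 7 | (4S)-4,8-dimethylnon-7-en-2-one | CC(=O)C[C@@H](C)CCC=C(C)C
F3 | step 7 | (4S)-7-hydroxy-4-methylheptan-2-one | CC(=O)C[C@@H](C)CCCO
F4 | step 7 | trimethyl{[(4S)-4-methyl-7-(trimethylsilyloxy)hept-1-en-2-yl]oxy}silane | C=C(O[Si](C)(C)C)C[C@@H](C)CCCO[Si](C)(C)C
F5 | step 7 | (4R,5R)-4-ethenyl-5-[(4S)-7-hydroxy-4-methyl-2-oxoheptyl]oxolan-2-one | O=C1C[C@H](C=C)[C@@H](CC(=O)C[C@@H](C)CCCO)O1
F6 | step 7 | (2R,3S)-2-[(4S)-7-hydroxy-4-methyl-2-oxoheptyl]-5-oxooxolane-3-carbaldehyde | O=C1C[C@H](C=O)[C@@H](CC(=O)C[C@@H](C)CCCO)O1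
F7 | step 10 | 5,6-epoxide of 15 with the oxirane oxygen on the same face as H-7 (5S,6R) | C=C1C[C@H]2OC(=O)C(=C)[C@@H]2[C@H]3O[C@@]13[C@@H](C)CCCO
F8 | step 10 | [(3aR,4R,7aR)-4-hydroxy-5-[(2S)-5-hydroxypentan-2-yl]-3-methylidene-2-oxo-2,3,3a,4,7,7a-hexahydro-1-benzofuran-6-yl]methyl 2-methylprop-2-enoate | C=C(C)C(=O)OCC1=C([C@@H](C)CCCO)[C@H](O)[C@H]2C(=C)C(=O)O[C@@H]2C1
F9 | step 11 | (3aR,4S,7aR)-6-(bromomethyl)-4-hydroxy-5-[(2S)-5-hydroxypentan-2-yl]-3-methylidene-3a,4,7,7a-tetrahydro-1-benzofuran-2(3H)-one | BrCC1=C([C@@H](C)CCCO)[C@@H](O)[C@H]2C(=C)C(=O)O[C@@H]2C1
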